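**Plan**
1. Cuts (benzofuran numbering O1, C2, C3, C3a, C4–C7, C7a; C9 = hydroxymethyl carbon): after deprotection and exchange of the C7 methoxy for bromide, benzene ring A is cut at C3a–C4 and C7–C7a. This leaves C4–C7 as methyl 3-bromocoumalate and O1/C2/C3/C3a/C7a as the O-silyl ketene acetal of a trans-β,γ-disubstituted butyrolactone, which is cut at C2–C3 (aldol) and at its lactone C–O bond.
2. Enabling feature: ring A carries O1 on C7a para to the C5 ester and a heteroatom on C7. A 3-substituted 2-pyrone-5-carboxylate and a ketene acetal deliver exactly this pattern once CO2 and the exocyclic acetal oxygen are lost.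
3. Forward order: the five-membered oxygen ring is made first as a γ-lactone (aldol, lactonisation), the exocyclic carboxyl is reduced to C9, and the lactone is O-silylated. Ring A is then grown on it in one operation; bromide-to-methoxide exchange and two deprotections finish.
4. Stereochemistry: C2 (S) and C3 (R) both come from one auxiliary-controlled boron syn-aldol with (S)-4-benzyloxazolidinone. Lactonisation turns syn into trans, and both centres are spectators afterwards.

Key step: step 8

Remark on protecting groups: the phenol is carried as a benzyl ether (O-benzylvanillin is commercial), because an aryl silyl ether would not be expected to survive the hydroxide/peroxide and carbonate/methanol steps; the primary alcohol is carried as a TBS ether. Abbreviations: Ar = 4-(benzyloxy)-3-methoxyphenyl, TBS = tert-butyldimethylsilyl.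
Assumption: the bromine adduct of methyl coumalate in step 7 is taken to be the trans-3,4-dibromide; a regioisomeric adduct would give the same 3-bromopyrone on dehydrobromination.

**Step 1**
Reactants: 1 (S)-4-benzyl-1,3-oxazolidin-2-one; 2 methyl 4-chloro-4-oxobutanoate
Product: 3 methyl 4-[(4S)-4-benzyl-2-oxo-1,3-oxazolidin-3-yl]-4-oxobutanoate
Conditions: Et3N, DMAP (cat.), CH2Cl2, 0 °C → rt
Reagents that add atoms: none
Why: N-acylation of the oxazolidinone by the acid chloride under nucleophilic (DMAP) catalysis is standard and leaves the methyl ester untouched.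

**Step 2**
Reactants: 3 methyl 4-[(4S)-4-benzyl-2-oxo-1,3-oxazolidin-3-yl]-4-oxobutanoate; 4 4-(benzyloxy)-3-methoxybenzaldehyde
Product: 7 (4S)-4-benzyl-3-{[(2S,3S)-2-Ar-5-oxooxolan-3-yl]carbonyl}-1,3-oxazolidin-2-one (trans lactone imide), via dibutylboron Z-enolate 5 (not isolated), via syn-aldol hydroxy ester 6 (not isolated)
Conditions: Bu2BOTf, i-Pr2NEt, CH2Cl2, 0 °C; 4, −78 → 0 °C; pH 7 buffer, MeOH, 30% H2O2, 0 °C → rt; crude: PPTS (cat.), CH2Cl2, rt
Reagents that add atoms: none
Why: Evans boron syn-aldol, in which the Z-enolate 5 (formed only at the imide α-carbon) should add to 4 through a chair Zimmerman–Traxler transition state on the face away from the auxiliary benzyl group and so set both centres (S,S) in 6, whose hydroxyl then closes onto the γ-ester (5-exo-trig lactonisation, loss of methanol) so that syn becomes trans in 7.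

**Step 3**
Reactants: 7 trans lactone imide
Product: 9 (2S,3S)-2-Ar-5-oxooxolane-3-carboxylic acid, via peroxy acid 8 (not isolated)
Conditions: LiOH, 30% H2O2, THF/H2O (3:1), 0 °C; aq. Na2SO3; 1 M HCl to pH 2
Reagents that add atoms: hydrogen peroxide (as lithium hydroperoxide), OO
Why: Hydroperoxide should attack the exocyclic imide carbonyl selectively (standard auxiliary cleavage), peroxy acid 8 is reduced in the flask, and any lactone opened by hydroxide should reclose on acidification because only the γ-lactone can form.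

**Step 4**
Reactants: 9 (2S,3S)-2-Ar-5-oxooxolane-3-carboxylic acid
Product: 10 (4R,5S)-5-Ar-4-(hydroxymethyl)oxolan-2-one
Conditions: BH3·SMe2, THF, 0 °C → rt; MeOH quench
Reagents that add atoms: none
Why: Borane reduces a carboxylic acid much faster than a lactone (the usual conversion of paraconic acids into hydroxymethyl lactones), and the non-basic medium avoids translactonisation; the descriptor at C4 changes to R only through CIP priorities.

**Step 5**
Reactants: 10 (4R,5S)-5-Ar-4-(hydroxymethyl)oxolan-2-one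
Product: 11 (4R,5S)-5-Ar-4-{[(tert-butyldimethylsilyl)oxy]methyl}oxolan-2-one
Conditions: TBSCl, imidazole, DMF, 0 °C → rt
Reagents that add atoms: tert-butyldimethylsilyl chloride, CC(C)(C)[Si](C)(C)Cl
Why: Standard silylation of a primary alcohol under imidazole, mild enough that the hydroxymethyl lactone should not rearrange.

**Step 6**
Reactants: 11 (4R,5S)-5-Ar-4-{[(tert-butyldimethylsilyl)oxy]methyl}oxolan-2-one
Product: 13 tert-butyl{[(2S,3R)-2-Ar-3-{[(tert-butyldimethylsilyl)oxy]methyl}-2,3-dihydrofuran-5-yl]oxy}dimethylsilane (cyclic silyl ketene acetal), via lithium enolate 12 (not isolated)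
Conditions: LDA, THF, −78 °C; TBSCl, DMPU, −78 → 0 °C; pentane, filtration under Ar (no aqueous work-up), used crude
Reagents that add atoms: tert-butyldimethylsilyl chloride, CC(C)(C)[Si](C)(C)Cl
Why: Kinetic deprotonation at the only enolisable position and O-silylation of enolate 12 with TBSCl in the presence of DMPU is the standard route to 2-silyloxy-4,5-dihydrofurans, and the enolate has no β-leaving group, so the two stereocentres should be untouched.

**Step 7**
Reactants: 14 methyl coumalate (methyl 2-oxo-2H-pyran-5-carboxylate)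
Product: 16 methyl 3-bromo-2-oxo-2H-pyran-5-carboxylate, via dibromo adduct 15 (not isolated)
Conditions: Br2, CH2Cl2, 0 °C → rt; Et3N, 0 °C
Reagents that add atoms: bromine, BrBr
Why: Bromination–dehydrobromination, the usual entry to 3-bromo-2-pyrones: bromine adds to the C3=C4 bond (C5 is blocked by the ester) and triethylamine removes HBr by E1cB from the α-bromo position.

**Step 8**
Reactants: 13 cyclic silyl ketene acetal; 16 methyl 3-bromo-2-oxo-2H-pyran-5-carboxylate
Product: 19 methyl (2S,3R)-2-Ar-7-bromo-3-{[(tert-butyldimethylsilyl)oxy]methyl}-2,3-dihydro-1-benzofuran-5-carboxylate, via bridged lactone adduct 17 (not isolated), via dihydroarene 18 (not isolated)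
Conditions: PhMe, i-Pr2NEt (0.1 equiv), 60 → 110 °C, sealed tube, Ar
Reagents that add atoms: none
Why: In an inverse-electron-demand Diels–Alder reaction the electron-rich alkene of 13 should add across C6 and C3 of the electron-poor pyrone 16, its nucleophilic carbon (future C3a) bonding to C6, the terminus made electrophilic by both the C5 ester and the ring carbonyl, and its acetal carbon (future C7a) bonding to the brominated C3 (future C7), to give bridged lactone 17. Retro-[4+2] loss of carbon dioxide from 17 should give the cis-fused dihydroarene 18, and elimination of tert-butyldimethylsilanol across C7a–C3a then aromatises it to 19. The closest known reaction type is the cycloaddition of 2-pyrone-5-carboxylates with ketene acetals, which gives para-alkoxybenzoates after loss of carbon dioxide and alcohol. Ring A is the only ring closed; it forms by intermolecular [4+2] cycloaddition (bonds C3a–C4 and C7–C7a) onto the existing five-membered ring and is made permanent by aromatisation. No lasting stereocentre is created, since the sp3 centres of 17 and 18 disappear on aromatisation and C2 and C3 are not involved. The step needs O1 to end up para to the ester, which the polarisation of the pyrone by its C5 ester should secure, and it needs the exocyclic silyloxy group to leave in preference to the ring oxygen, which is favoured because silanolate is the better leaving group, sits cis to the C3a hydrogen and its loss keeps the five-membered ring.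

**Step 9**
Reactants: 19 7-bromo dihydrobenzofuran ester
Product: 20 methyl (2S,3R)-2-Ar-3-{[(tert-butyldimethylsilyl)oxy]methyl}-7-methoxy-2,3-dihydro-1-benzofuran-5-carboxylate
Conditions: tBuBrettPhos Pd G3 (3 mol%), Cs2CO3, MeOH (10 equiv), 1,4-dioxane, 60 °C
Reagents that add atoms: methanol, CO
Why: Palladium-catalysed C–O cross-coupling of an aryl bromide with methanol, where the bulky biaryl phosphine favours C–O reductive elimination over β-hydride elimination; carbonate/methanol should leave the methyl ester (degenerate exchange), benzyl ether and primary silyl ether intact.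

**Step 10**
Reactants: 20 7-methoxy silyl ether
Product: 21 methyl (2S,3R)-2-Ar-3-(hydroxymethyl)-7-methoxy-2,3-dihydro-1-benzofuran-5-carboxylate (O-benzylcurlignan)
Conditions: TBAF, AcOH, THF, 0 °C → rt
Reagents that add atoms: none
Why: Fluoride cleavage of the primary silyl ether, buffered with acetic acid so that the methyl ester and the benzylic centres see no strong base.

**Step 11**
Reactants: 21 O-benzylcurlignan
Product: 22 curlignan, methyl (2S,3R)-2-(4-hydroxy-3-methoxyphenyl)-3-(hydroxymethyl)-7-methoxy-2,3-dihydro-1-benzofuran-5-carboxylate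
Conditions: H2 (1 atm), 10% Pd/C, EtOAc, rt
Reagents that add atoms: none
Why: Hydrogenolysis of an aryl benzyl ether under mild conditions, which 2-aryl-2,3-dihydrobenzofurans are known to tolerate, so the cyclic benzylic ether and both stereocentres should remain.

**Compound list**
1 | (S)-4-benzyl-1,3-oxazolidin-2-one | O=C1N[C@@H](Cc2ccccc2)CO1 | starting material
2 | methyl 4-chloro-4-oxobutanoate | COC(=O)CCC(=O)Cl | starting material
3 | methyl 4-[(4S)-4-benzyl-2-oxo-1,3-oxazolidin-3-yl]-4-oxobutanoate | COC(=O)CCC(=O)N1C(=O)OC[C@@H]1Cc1ccccc1 | intermediate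
4 | 4-(benzyloxy)-3-methoxybenzaldehyde (O-benzylvanillin) | COc1cc(C=O)ccc1OCc1ccccc1 | starting material
5 | methyl (3Z)-4-[(4S)-4-benzyl-2-oxo-1,3-oxazolidin-3-yl]-4-[(dibutylboranyl)oxy]but-3-enoate (Z-boron enolate, not isolated) | CCCCB(CCCC)O/C(=C\CC(=O)OC)N1C(=O)OC[C@@H]1Cc1ccccc1 | intermediate
6 | methyl (3S)-4-[(4S)-4-benzyl-2-oxo-1,3-oxazolidin-3-yl]-3-[(S)-[4-(benzyloxy)-3-methoxyphenyl](hydroxy)methyl]-4-oxobutanoate (syn aldol, not isolated) | COC(=O)C[C@H](C(=O)N1C(=O)OC[C@@H]1Cc1ccccc1)[C@H](O)c1ccc(OCc2ccccc2)c(OC)c1 | intermediate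
7 | (4S)-4-benzyl-3-{[(2S,3S)-2-[4-(benzyloxy)-3-methoxyphenyl]-5-oxooxolan-3-yl]carbonyl}-1,3-oxazolidin-2-one | O=C1C[C@H](C(=O)N2C(=O)OC[C@@H]2Cc2ccccc2)[C@@H](c2ccc(OCc3ccccc3)c(OC)c2)O1 | intermediate
8 | (2S,3S)-2-[4-(benzyloxy)-3-methoxyphenyl]-5-oxooxolane-3-carboperoxoic acid (not isolated) | O=C1C[C@H](C(=O)OO)[C@@H](c2ccc(OCc3ccccc3)c(OC)c2)O1 | intermediate
9 | (2S,3S)-2-[4-(benzyloxy)-3-methoxyphenyl]-5-oxooxolane-3-carboxylic acid | O=C1C[C@H](C(=O)O)[C@@H](c2ccc(OCc3ccccc3)c(OC)c2)O1 | intermediate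
10 | (4R,5S)-5-[4-(benzyloxy)-3-methoxyphenyl]-4-(hydroxymethyl)oxolan-2-one | O=C1C[C@H](CO)[C@@H](c2ccc(OCc3ccccc3)c(OC)c2)O1 | intermediate
11 | (4R,5S)-5-[4-(benzyloxy)-3-methoxyphenyl]-4-{[(tert-butyldimethylsilyl)oxy]methyl}oxolan-2-one | O=C1C[C@H](CO[Si](C)(C)C(C)(C)C)[C@@H](c2ccc(OCc3ccccc3)c(OC)c2)O1 | intermediate
12 | lithium (2S,3R)-2-[4-(benzyloxy)-3-methoxyphenyl]-3-{[(tert-butyldimethylsilyl)oxy]methyl}-2,3-dihydrofuran-5-olate (not isolated) | [Li+].[O-]C1=C[C@H](CO[Si](C)(C)C(C)(C)C)[C@@H](c2ccc(OCc3ccccc3)c(OC)c2)O1 | intermediate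
13 | tert-butyl{[(2S,3R)-2-[4-(benzyloxy)-3-methoxyphenyl]-3-{[(tert-butyldimethylsilyl)oxy]methyl}-2,3-dihydrofuran-5-yl]oxy}dimethylsilane | CC(C)(C)[Si](C)(C)OC1=C[C@H](CO[Si](C)(C)C(C)(C)C)[C@@H](c2ccc(OCc3ccccc3)c(OC)c2)O1 | intermediate
14 | methyl coumalate (methyl 2-oxo-2H-pyran-5-carboxylate) | COC(=O)C1=COC(=O)C=C1 | starting material
15 | methyl trans-3,4-dibromo-2-oxo-3,4-dihydro-2H-pyran-5-carboxylate (racemic, one enantiomer drawn, not isolated) | COC(=O)C1=COC(=O)[C@H](Br)[C@H]1Br | intermediate
16 | methyl 3-bromo-2-oxo-2H-pyran-5-carboxylate | COC(=O)C1=COC(=O)C(Br)=C1 | intermediate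
17 | bridged [4+2] adduct of 13 and 16: 2-oxabicyclo[2.2.2]oct-5-en-3-one with Br on the bridgehead next to the lactone carbonyl, fused to the tetrahydrofuran ring (mixture at the four transient centres, not isolated) | COC(=O)C1=CC2(Br)C(=O)OC1C1C2(O[Si](C)(C)C(C)(C)C)O[C@H](c2ccc(OCc3ccccc3)c(OC)c2)[C@H]1CO[Si](C)(C)C(C)(C)C | intermediate
18 | methyl (2S,3R)-2-[4-(benzyloxy)-3-methoxyphenyl]-7-bromo-7a-[(tert-butyldimethylsilyl)oxy]-3-{[(tert-butyldimethylsilyl)oxy]methyl}-2,3,3a,7a-tetrahydro-1-benzofuran-5-carboxylate (cis-fused, 3a/7a transient, not isolated) | COC(=O)C1=CC2[C@H](CO[Si](C)(C)C(C)(C)C)[C@@H](c3ccc(OCc4ccccc4)c(OC)c3)OC2(O[Si](C)(C)C(C)(C)C)C(Br)=C1 | intermediate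
19 | methyl (2S,3R)-2-[4-(benzyloxy)-3-methoxyphenyl]-7-bromo-3-{[(tert-butyldimethylsilyl)oxy]methyl}-2,3-dihydro-1-benzofuran-5-carboxylate | COC(=O)c1cc(Br)c2c(c1)[C@H](CO[Si](C)(C)C(C)(C)C)[C@@H](c1ccc(OCc3ccccc3)c(OC)c1)O2 | intermediate
20 | methyl (2S,3R)-2-[4-(benzyloxy)-3-methoxyphenyl]-3-{[(tert-butyldimethylsilyl)oxy]methyl}-7-methoxy-2,3-dihydro-1-benzofuran-5-carboxylate | COC(=O)c1cc(OC)c2c(c1)[C@H](CO[Si](C)(C)C(C)(C)C)[C@@H](c1ccc(OCc3ccccc3)c(OC)c1)O2 | intermediate
21 | methyl (2S,3R)-2-[4-(benzyloxy)-3-methoxyphenyl]-3-(hydroxymethyl)-7-methoxy-2,3-dihydro-1-benzofuran-5-carboxylate | COC(=O)c1cc(OC)c2c(c1)[C@H](CO)[C@@H](c1ccc(OCc3ccccc3)c(OC)c1)O2 | intermediate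
22 | curlignan, methyl (2S,3R)-2-(4-hydroxy-3-methoxyphenyl)-3-(hydroxymethyl)-7-methoxy-2,3-dihydro-1-benzofuran-5-carboxylate | COC(=O)c1cc(OC)c2c(c1)[C@H](CO)[C@@H](c1ccc(O)c(OC)c1)O2 | target

**Step count**
Total: 11 steps. Longest linear sequence: 10 steps (steps 1–6 and 8–11); step 7 is a one-step side branch.

**Steps most likely to fail**

Step 8. The dihydroarene may aromatise by cleavage of the ring C7a–O1 bond instead of by loss of silanol, which opens the five-membered ring; the ketene acetal may also be hydrolysed by adventitious water before it is consumed. The fallback sets out from 13 and 16, passes through 17 and 18 as before, and accepts the ring opening. The ring-opened aryl silyl ether, methyl 3-bromo-4-[(tert-butyldimethylsilyl)oxy]-5-[(1S,2R)-1-Ar-3-[(tert-butyldimethylsilyl)oxy]-1-hydroxypropan-2-yl]benzoate F1, should lose its electron-poor aryl silyl group with K2CO3 in MeOH at 0 °C (which should also collapse any remaining 18), giving the bromophenol methyl 3-bromo-4-hydroxy-5-[(1S,2R)-1-Ar-3-[(tert-butyldimethylsilyl)oxy]-1-hydroxypropan-2-yl]benzoate F2 with the primary silyl ether intact. Catalytic p-TsOH (or BF3·OEt2) in CH2Cl2 at low temperature should then ionise the para-alkoxybenzylic alcohol, and the phenol oxygen should close the ring 5-exo onto the cation anti to the C3 substituent. This is the known acid-mediated cyclodehydration to trans-2-aryl-2,3-dihydrobenzofurans, and it comes back to the route at 19.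

Step 6. The enolate may be silylated on carbon instead of oxygen, or the ketene acetal may hydrolyse back to the lactone during isolation. The fallback sets out from 11 and replaces the silyloxy leaving group by a thioether. Lawesson's reagent in toluene at 100 °C should give the thionolactone (4R,5S)-5-Ar-4-{[(tert-butyldimethylsilyl)oxy]methyl}oxolane-2-thione F3. LDA at −78 °C followed by MeI should alkylate the soft sulfur and give the hydrolytically robust ketene O,S-acetal (2S,3R)-2-Ar-3-{[(tert-butyldimethylsilyl)oxy]methyl}-5-(methylsulfanyl)-2,3-dihydrofuran F4. Heating F4 with 16 in toluene should lead through the bridged adduct F5 and, after loss of carbon dioxide, the 7a-(methylsulfanyl) dihydroarene F6, which aromatises by loss of methanethiol, a much better leaving group than the ring alkoxide. This bypasses 13 and comes back to the route at 19.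

Step 9. The aryl bromide may be reduced (β-hydride elimination from the palladium methoxide) or react sluggishly at the ortho-alkoxy position. The fallback sets out from 19 and makes the C–O bond by oxidation instead of coupling. Miyaura borylation (B2pin2, Pd(dppf)Cl2, KOAc, dioxane, 80 °C) should give the pinacol boronate methyl (2S,3R)-2-Ar-3-{[(tert-butyldimethylsilyl)oxy]methyl}-7-(4,4,5,5-tetramethyl-1,3,2-dioxaborolan-2-yl)-2,3-dihydro-1-benzofuran-5-carboxylate F7. Oxidation with NaBO3·4H2O in THF/H2O at rt should give the phenol methyl (2S,3R)-2-Ar-3-{[(tert-butyldimethylsilyl)oxy]methyl}-7-hydroxy-2,3-dihydro-1-benzofuran-5-carboxylate F8. O-Methylation with MeI and K2CO3 in acetone comes back to the route at 20.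

**Further compounds**
F1 | step 8 | methyl 3-bromo-4-[(tert-butyldimethylsilyl)oxy]-5-[(1S,2R)-1-[4-(benzyloxy)-3-methoxyphenyl]-3-[(tert-butyldimethylsilyl)oxy]-1-hydroxypropan-2-yl]benzoate | COC(=O)c1cc(Br)c(O[Si](C)(C)C(C)(C)C)c(c1)[C@H](CO[Si](C)(C)C(C)(C)C)[C@H](O)c1ccc(OCc2ccccc2)c(OC)c1
F2 | step 8 | methyl 3-bromo-5-[(1S,2R)-1-[4-(benzyloxy)-3-methoxyphenyl]-3-[(tert-butyldimethylsilyl)oxy]-1-hydroxypropan-2-yl]-4-hydroxybenzoate | COC(=O)c1cc(Br)c(O)c(c1)[C@H](CO[Si](C)(C)C(C)(C)C)[C@H](O)c1ccc(OCc2ccccc2)c(OC)c1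
F3 | step 6 | (4R,5S)-5-[4-(benzyloxy)-3-methoxyphenyl]-4-{[(tert-butyldimethylsilyl)oxy]methyl}oxolane-2-thione | S=C1C[C@H](CO[Si](C)(C)C(C)(C)C)[C@@H](c2ccc(OCc3ccccc3)c(OC)c2)O1
F4 | step 6 | (2S,3R)-2-[4-(benzyloxy)-3-methoxyphenyl]-3-{[(tert-butyldimethylsilyl)oxy]methyl}-5-(methylsulfanyl)-2,3-dihydrofuran | CSC1=C[C@H](CO[Si](C)(C)C(C)(C)C)[C@@H](c2ccc(OCc3ccccc3)c(OC)c2)O1
F5 | step 6 | bridged [4+2] adduct of F4 and 16 (methylsulfanyl analogue of 17, transient centres undefined) | COC(=O)C1=CC2(Br)C(=O)OC1C1C2(SC)O[C@H](c2ccc(OCc3ccccc3)c(OC)c2)[C@H]1CO[Si](C)(C)C(C)(C)C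
F6 | step 6 | methyl (2S,3R)-2-[4-(benzyloxy)-3-methoxyphenyl]-7-bromo-3-{[(tert-butyldimethylsilyl)oxy]methyl}-7a-(methylsulfanyl)-2,3,3a,7a-tetrahydro-1-benzofuran-5-carboxylate | COC(=O)C1=CC2[C@H](CO[Si](C)(C)C(C)(C)C)[C@@H](c3ccc(OCc4ccccc4)c(OC)c3)OC2(SC)C(Br)=C1
F7 | step 9 | methyl (2S,3R)-2-[4-(benzyloxy)-3-methoxyphenyl]-3-{[(tert-butyldimethylsilyl)oxy]methyl}-7-(4,4,5,5-tetramethyl-1,3,2-dioxaborolan-2-yl)-2,3-dihydro-1-benzofuran-5-carboxylate | COC(=O)c1cc(B4OC(C)(C)C(C)(C)O4)c2c(c1)[C@H](CO[Si](C)(C)C(C)(C)C)[C@@H](c1ccc(OCc3ccccc3)c(OC)c1)O2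
F8 | step 9 | methyl (2S,3R)-2-[4-(benzyloxy)-3-methoxyphenyl]-3-{[(tert-butyldimethylsilyl)oxy]methyl}-7-hydroxy-2,3-dihydro-1-benzofuran-5-carboxylate | COC(=O)c1cc(O)c2c(c1)[C@H](CO[Si](C)(C)C(C)(C)C)[C@@H](c1ccc(OCc3ccccc3)c(OC)c1)O2
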